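**Remark on the chemistry:** target 11 has no stereocentre, no stereogenic axis and no C=C bond. It is achiral, so the given SMILES defines it fully and no step has to control configuration.

## Analysis of the target

- Target 11 (C33H36O8) is an open array of four benzene rings. Two identical bibenzyl halves are joined through one methylene carbon, C7.
- Locants used throughout: in the inner rings A/A′, C1 carries C7, C2 carries OMe, C4 carries OH, and C6 carries the chain CαH2–CβH2. The outer rings B/B′ are 4-hydroxy-3-methoxyphenyl groups on Cβ.
- With no stereocentres, the problem is one of regiochemistry, crowding and differentiation of oxygen atoms.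
- Each ring A is 1,2,4,6-tetrasubstituted, with its two carbon substituents on the adjacent atoms C1 and C6. C7 therefore sits between four ortho substituents (two OMe, two chains).
- C1 is also the most hindered of the three nucleophilic positions of a 5-alkylresorcinol monoether.
- In each ring A the oxygen at C2 is methylated and that at C4 is free. The same distinction holds in ring B.
- The four electron-rich phenols are sensitive to oxidation. A diarylmethane para to OH is labile to strong acid by ipso protonation and scrambling. The phenols should therefore appear last, and strong acid should be avoided.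
- The feature the route exploits: Cα is bonded to C6/C6′, the ring atoms ortho to C1/C1′, while the other ortho atoms C2/C2′ are blocked by OMe.
  - If C7 is a carbonyl carbon, its oxygen can deliver a metal through a five-membered chelate O=C7–C1–C6–M to exactly the C6–H and C6′–H bonds that must become C6–Cα and C6′–Cα′.
  - The 2,4-dioxygenation of both rings is that of the commodity UV absorber 1.

## Retrosynthetic reasoning

**11 ⇒ 8.** No skeletal bond is cut. The four phenols are traced back to benzyl ethers and C7H2 to a carbinol C7H–OH. All five C–O bonds are benzylic, so one hydrogenolysis should release them together (through 9 and 10). The sensitive tetraphenol then appears only in the last flask.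

**8 ⇒ 7.** C7 is raised to the ketone level. This costs one hydride reduction. In return, the bridge carbon becomes the control element for the whole skeleton, because a ketone is a directing group and a methylene group is not.

**7 ⇒ 3 + 2 × 5 (via 6).** This is the key cut: both C6–Cα bonds at once.
- Cutting C7–C1 would return to an electrophilic substitution at the worst of three activated positions.
- Cutting Cα–Cβ would need a benzylic handle on C6 that first has to be installed.
- Cutting C6–Cα leaves only a C–H bond on the arene side and a vinyl group on the other side.
- The forward reaction has to add C6–H and C6′–H across two molecules of 5 with the aryl carbon going to the terminal alkene carbon.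
- Three components give all 33 skeletal carbons in one operation. The regiochemistry of ring A is dictated by the position of C7=O, not by the electronics of the ring.
- The symmetry of the core is kept throughout, so both ends are elaborated at the same time.

**3 ⇒ 2 ⇒ 1.** Only O–C bonds are cut. In 1 the C2/C2′ hydroxyl groups are hydrogen-bonded to C7=O and the C4/C4′ hydroxyl groups are not. O-Benzylation therefore takes the free pair first, and forcing O-methylation takes the chelated pair second. The carbonyl group thus also solves the differentiation of the two oxygens of ring A.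

**5 ⇒ 4.** The vinyl C=C is cut by carbonyl methylenation. Compound 4 already carries ring B with its methyl ether, and its phenol bears the same protecting group as ring A.

## Alternatives that were turned down

**Alternative 1:** the textbook disconnection of both C7–C1 bonds.
- Forward key step: acid-catalysed condensation of two molecules of the monomeric bibenzyl A1 with formaldehyde A2 (hydroxymethylation, ionisation, Friedel–Crafts alkylation).
- Ring A of A1 has three C–H positions, each ortho or para to both oxygens. The one required lies between OMe and the chain and is the most hindered.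
- Ring B is a free guaiacol and competes as a nucleophile.
- Product 11 keeps four activated positions and reacts on to oligomers.
- The condensation is reversible in acid, so a mixture is the thermodynamic outcome.
- A1 itself needs an olefination/hydrogenation sequence with two differentiated phenols, so nothing is saved in steps.

**Alternative 2:** disconnection of rings A and A′ themselves (bonds C1–C2 and C5–C6 in each ring).
- Forward key step: double Diels–Alder/aromatisation of the cross-conjugated diynone A3 with two molecules of the ketene-acetal diene A4, giving the benzophenone A5.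
- The polarity match is right: the CH2 terminus of A4 attacks the β-alkyne carbon and the acetal terminus bonds to the α-carbon. The pattern 2-OMe/4-OH/6-alkyl would be set twice.
- It was turned down on step economy. It builds two benzene rings that can be bought already joined in 1.
- A3 needs about five steps (halide, C3 homologation, desilylation, formate coupling, oxidation) and A4 two or three more.
- A5 has free para-phenols that deactivate the hindered ketone towards hydride.

**Alternative 3:** disconnection of C6–Cα and C1–C7 in each ring at once, through an aryne.
- Forward key step: ortho-lithiation and fluoride loss from the silyl ether A6, addition of the Grignard reagent A7 at C6 of the aryne, and capture of the resulting C1-magnesium species by half an equivalent of a formate ester. This pseudo-five-component coupling would give carbinol A8.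
- The regiochemistry of addition (nucleophile meta to OMe) is right, but the stoichiometry works against itself.
- A7 must be in excess to outrun addition of the aryllithium to the aryne. Any excess of this unhindered alkyl nucleophile then consumes the C1 electrophile before the hindered aryl nucleophile does, which gives crossed carbinols.
- Site-selective lithiation depends on steric shielding alone.
- Both A6 and A7 have to be made, and two kinds of protecting group have to be removed.

Key step: step 4

## Route

**Step 1**
Reactants: 1 2,2′,4,4′-tetrahydroxybenzophenone
Product: 2 bis[4-(benzyloxy)-2-hydroxyphenyl]methanone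
Conditions: BnBr (2.1 equiv), K2CO3 (2.2 equiv), acetone, reflux
Reagents that add atoms: benzyl bromide, BrCc1ccccc1
Why: Williamson ether synthesis; the C2/C2′ hydroxyl groups are tied up in hydrogen bonds to C7=O and are less acidic and less nucleophilic, so a limited amount of base and halide should alkylate only the C4/C4′ hydroxyl groups, as in the standard 4-O-alkylation of 2,4-dihydroxyaryl ketones.

**Step 2**
Reactants: 2 bis[4-(benzyloxy)-2-hydroxyphenyl]methanone
Product: 3 bis[4-(benzyloxy)-2-methoxyphenyl]methanone
Conditions: MeI (6 equiv), K2CO3 (4 equiv), DMF, 50 °C, closed vessel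
Reagents that add atoms: methyl iodide, CI
Why: Williamson O-methylation of chelated phenols; a polar aprotic solvent, excess base and a small electrophile overcome the hydrogen bond, and nothing else in 2 can be alkylated.

**Step 3**
Reactants: 4 4-(benzyloxy)-3-methoxybenzaldehyde (O-benzylvanillin)
Product: 5 1-(benzyloxy)-4-ethenyl-2-methoxybenzene (4-benzyloxy-3-methoxystyrene)
Conditions: Ph3PCH3Br (1.3 equiv), KOt-Bu (1.25 equiv), THF, 0 °C to rt
Reagents that add atoms: methyltriphenylphosphonium bromide, C[P+](c1ccccc1)(c1ccccc1)c1ccccc1.[Br-]
Why: Wittig methylenation of a non-enolisable aromatic aldehyde; the ethers are inert to the ylide and no alkene geometry arises.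

**Step 4**
Reactants: 3 bis[4-(benzyloxy)-2-methoxyphenyl]methanone; 5 1-(benzyloxy)-4-ethenyl-2-methoxybenzene (two molecules are incorporated)
Product: 7 bis[4-(benzyloxy)-2-{2-[4-(benzyloxy)-3-methoxyphenyl]ethyl}-6-methoxyphenyl]methanone, via [4-(benzyloxy)-2-{2-[4-(benzyloxy)-3-methoxyphenyl]ethyl}-6-methoxyphenyl][4-(benzyloxy)-2-methoxyphenyl]methanone 6 (not isolated)
Conditions: 5 (4 equiv), [RuCl2(p-cymene)]2 (5 mol %), HCO2Na (30 mol %), P(4-CF3C6H4)3 (15 mol %), 1,4-dioxane, 100 °C, sealed tube, Ar
Reagents that add atoms: none
Why: Murai reaction, i.e. ruthenium-catalysed ketone-directed addition of an ortho C–H bond across an alkene, in its anti-Markovnikov styrene variant, used twice on one carbonyl group so that three components give the whole C33 skeleton. The low-valent Ru hydride species formed from the precatalyst, formate and the phosphine binds the C7=O oxygen and inserts reversibly into C6–H to give the five-membered ruthenacycle O=C7–C1–C6–Ru(H); 5 inserts into Ru–H with Ru at the terminal carbon, and rate-limiting C–C reductive elimination forms C6–Cα to give 6, which enters the same cycle at C6′–H to give 7. Site selectivity is secured by the substrate: C2/C2′ are blocked by OMe, so each ring offers exactly one ortho C–H, and C3–H, C5–H, the benzyl groups and ring B of 5 cannot reach the metal through a five-membered chelate. Linear selectivity is needed twice and is secured by the crowding at the ruthenacycle, by the electron-rich aryl group of 5, which stabilises a benzylic Ru–C bond poorly, and by the electron-poor phosphine, which speeds up reductive elimination from the primary alkyl. The second alkylation remains possible because in 6 the 2,6-disubstituted ring turns out of the carbonyl plane and leaves ring A′ coplanar with C7=O, with the oxygen turned away from C2′–OMe and towards C6′–H. C–H must win over the C2–OMe bond, which low-valent Ru can also cleave in o-methoxyaryl ketones; C–H insertion is the faster process and the excess of 5 drains the hydride towards product. Over-alkylation is impossible, since 7 has no ortho C–H left. No ring is closed in the product and no stereocentre is formed.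

**Step 5**
Reactants: 7 bis[4-(benzyloxy)-2-{2-[4-(benzyloxy)-3-methoxyphenyl]ethyl}-6-methoxyphenyl]methanone
Product: 8 bis[4-(benzyloxy)-2-{2-[4-(benzyloxy)-3-methoxyphenyl]ethyl}-6-methoxyphenyl]methanol
Conditions: LiAlH4 (3 equiv), THF, reflux; H2O/aq NaOH work-up; used crude, no silica gel
Reagents that add atoms: none
Why: Hydride reduction of a diaryl ketone; the small AlH4− ion at reflux should reach a carbonyl group flanked by four ortho substituents, as with other 2,2′,6,6′-tetrasubstituted benzophenones, and because all phenols are masked no phenoxide deactivates C7=O. C7 carries two identical aryl groups and is not a stereocentre.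

**Step 6**
Reactants: 8 bis[4-(benzyloxy)-2-{2-[4-(benzyloxy)-3-methoxyphenyl]ethyl}-6-methoxyphenyl]methanol
Product: 11 4,4′-methylenebis{3-[2-(4-hydroxy-3-methoxyphenyl)ethyl]-5-methoxyphenol} (target), via bis{4-hydroxy-2-[2-(4-hydroxy-3-methoxyphenyl)ethyl]-6-methoxyphenyl}methanol 9 (not isolated), via 4-({4-hydroxy-2-[2-(4-hydroxy-3-methoxyphenyl)ethyl]-6-methoxyphenyl}methylidene)-3-[2-(4-hydroxy-3-methoxyphenyl)ethyl]-5-methoxycyclohexa-2,5-dien-1-one 10 (not isolated)
Conditions: H2 (3 atm), 10% Pd/C, EtOAc–EtOH 1:1, AcOH (5 vol %), rt
Reagents that add atoms: none
Why: Catalytic hydrogenolysis; the four aryl benzyl ethers should cleave first to give 9, whose C7–OH is doubly benzylic and para to two free phenols, so weak acid suffices to expel water to the p-quinone methide 10, which takes up hydrogen with rearomatisation. Methyl ethers and arenes are inert, and only a weak acid is present, so the product diarylmethane should not scramble.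

## Compound list

1 | 2,2′,4,4′-tetrahydroxybenzophenone | O=C(c1ccc(O)cc1O)c1ccc(O)cc1O | starting material
2 | bis[4-(benzyloxy)-2-hydroxyphenyl]methanone | O=C(c1ccc(OCc2ccccc2)cc1O)c1ccc(OCc2ccccc2)cc1O | intermediate
3 | bis[4-(benzyloxy)-2-methoxyphenyl]methanone | O=C(c1ccc(OCc2ccccc2)cc1OC)c1ccc(OCc2ccccc2)cc1OC | intermediate
4 | 4-(benzyloxy)-3-methoxybenzaldehyde | COc1cc(C=O)ccc1OCc1ccccc1 | starting material
5 | 1-(benzyloxy)-4-ethenyl-2-methoxybenzene | COc1cc(C=C)ccc1OCc1ccccc1 | intermediate
6 | [4-(benzyloxy)-2-{2-[4-(benzyloxy)-3-methoxyphenyl]ethyl}-6-methoxyphenyl][4-(benzyloxy)-2-methoxyphenyl]methanone | O=C(c1ccc(OCc2ccccc2)cc1OC)c1c(CCc2ccc(OCc3ccccc3)c(OC)c2)cc(OCc2ccccc2)cc1OC | intermediate (not isolated)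
7 | bis[4-(benzyloxy)-2-{2-[4-(benzyloxy)-3-methoxyphenyl]ethyl}-6-methoxyphenyl]methanone | O=C(c1c(CCc2ccc(OCc3ccccc3)c(OC)c2)cc(OCc2ccccc2)cc1OC)c1c(CCc2ccc(OCc3ccccc3)c(OC)c2)cc(OCc2ccccc2)cc1OC | intermediate
8 | bis[4-(benzyloxy)-2-{2-[4-(benzyloxy)-3-methoxyphenyl]ethyl}-6-methoxyphenyl]methanol | OC(c1c(CCc2ccc(OCc3ccccc3)c(OC)c2)cc(OCc2ccccc2)cc1OC)c1c(CCc2ccc(OCc3ccccc3)c(OC)c2)cc(OCc2ccccc2)cc1OC | intermediate
9 | bis{4-hydroxy-2-[2-(4-hydroxy-3-methoxyphenyl)ethyl]-6-methoxyphenyl}methanol | OC(c1c(CCc2ccc(O)c(OC)c2)cc(O)cc1OC)c1c(CCc2ccc(O)c(OC)c2)cc(O)cc1OC | intermediate (not isolated)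
10 | 4-({4-hydroxy-2-[2-(4-hydroxy-3-methoxyphenyl)ethyl]-6-methoxyphenyl}methylidene)-3-[2-(4-hydroxy-3-methoxyphenyl)ethyl]-5-methoxycyclohexa-2,5-dien-1-one (geometry of the exocyclic C=C not defined; it is lost in the next event) | O=C1C=C(CCc2ccc(O)c(OC)c2)C(=Cc2c(CCc3ccc(O)c(OC)c3)cc(O)cc2OC)C(OC)=C1 | intermediate (not isolated)
11 | 4,4′-methylenebis{3-[2-(4-hydroxy-3-methoxyphenyl)ethyl]-5-methoxyphenol} (CNP0079383.0, achiral) | COc1cc(CCc2cc(O)cc(OC)c2Cc2c(CCc3ccc(O)c(OC)c3)cc(O)cc2OC)ccc1O | target

## Step count and least certain steps

Total step count: 6. Longest linear sequence: 5 (1 → 2 → 3 → 7 → 8 → 11; step 3 is a one-step side branch).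

**Step 4 (key step).**
- Most likely failures:
  - The reaction stalls after the first alkylation, because reductive elimination at the crowded metal centre is slow.
  - Ruthenium inserts into the C2–OMe bond, which would tie up the catalyst or cost a methoxy group.
  - Some branched insertion of the styrene occurs.
  - Compound 5 polymerises thermally during a long reaction time.
- Fallback: sets out from 3 and 5 and comes back to the route at 11.
  - The redox-neutral hydroarylation is replaced by a dehydrogenative ortho-alkenylation under cationic Ru(II) catalysis ([RuCl2(p-cymene)]2, AgSbF6, Cu(OAc)2, 1,2-dichloroethane, 110 °C).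
  - This proceeds by carboxylate-assisted C–H metalation, alkene insertion and β-hydride elimination. It has no linear/branched issue and does not rest on a low-valent metal that attacks C–OMe.
  - It should give bis[4-(benzyloxy)-2-{(E)-2-[4-(benzyloxy)-3-methoxyphenyl]ethenyl}-6-methoxyphenyl]methanone F1.
  - LiAlH4 in THF then gives bis[4-(benzyloxy)-2-{(E)-2-[4-(benzyloxy)-3-methoxyphenyl]ethenyl}-6-methoxyphenyl]methanol F2.
  - The hydrogenation conditions of step 6 saturate both C=C bonds as well and deliver 11.

**Step 5.**
- Most likely failure: incomplete hydride delivery, because four ortho substituents shield the carbonyl carbon.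
- Fallback: sets out from 7 and comes back at 11.
  - Dissolving-metal reduction (Li, liquid NH3/THF, −33 °C, then solid NH4Cl while metal is still present) transfers electrons and does not need a nucleophile to approach C7.
  - This is the known reduction of aromatic ketones to the hydrocarbon. The same medium cleaves the four aryl benzyl ethers, so steps 5 and 6 are replaced by one operation.
  - This fallback makes no compound outside the list (F0).

**Step 6.**
- Most likely failures:
  - Hydrogenolysis at the hindered C7 is slow, so the material rests at the carbinol or its solvent ether.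
  - Ionisation at C7 is followed by Friedel–Crafts capture by the pendant ring B, closing a seven-membered ring through the position para to its OMe.
- Fallback: sets out from 8, passes through 9 (now isolated) and comes back at 11.
  - The benzyl ethers are removed under strictly neutral conditions (H2, Pd/C, EtOAc, no acid).
  - Compound 9 is then heated with NaBH4 in aqueous NaOH/EtOH. The phenoxide expels hydroxide to give 10, which borohydride traps by 1,6-addition.
  - No carbocation is involved at any point.
  - This fallback makes no compound outside the list (F0).

**Step 1.**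
- Most likely failure: loss of selectivity. Partial alkylation of a chelated hydroxyl group, or incomplete reaction at one C4 hydroxyl group, would give mixtures that are hard to separate.
- Fallback: sets out from 1 and comes back at 2.
  - Exhaustive benzylation (excess BnBr, K2CO3, DMF, 60 °C) gives bis[2,4-bis(benzyloxy)phenyl]methanone F3.
  - Chelation-controlled cleavage with MgBr2·OEt2 (toluene/Et2O, reflux) then removes only the two benzyl groups whose oxygen can bind magnesium together with C7=O.

## Further compounds

F1 | step 4 | bis[4-(benzyloxy)-2-{(E)-2-[4-(benzyloxy)-3-methoxyphenyl]ethenyl}-6-methoxyphenyl]methanone | O=C(c1c(/C=C/c2ccc(OCc3ccccc3)c(OC)c2)cc(OCc2ccccc2)cc1OC)c1c(/C=C/c2ccc(OCc3ccccc3)c(OC)c2)cc(OCc2ccccc2)cc1OC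
F2 | step 4 | bis[4-(benzyloxy)-2-{(E)-2-[4-(benzyloxy)-3-methoxyphenyl]ethenyl}-6-methoxyphenyl]methanol | OC(c1c(/C=C/c2ccc(OCc3ccccc3)c(OC)c2)cc(OCc2ccccc2)cc1OC)c1c(/C=C/c2ccc(OCc3ccccc3)c(OC)c2)cc(OCc2ccccc2)cc1OC
F0 | step 5 | none | none
F0 | step 6 | none | none
F3 | step 1 | bis[2,4-bis(benzyloxy)phenyl]methanone | O=C(c1ccc(OCc2ccccc2)cc1OCc1ccccc1)c1ccc(OCc2ccccc2)cc1OCc1ccccc1
A1 | alternative 1 | 4-[2-(3-hydroxy-5-methoxyphenyl)ethyl]-2-methoxyphenol | COc1cc(O)cc(CCc2ccc(O)c(OC)c2)c1
A2 | alternative 1 | formaldehyde | C=O
A3 | alternative 2 | 1,9-bis[4-(benzyloxy)-3-methoxyphenyl]nona-3,6-diyn-5-one | O=C(C#CCCc1ccc(OCc2ccccc2)c(OC)c1)C#CCCc1ccc(OCc2ccccc2)c(OC)c1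
A4 | alternative 2 | 1,1-dimethoxy-3-(trimethylsilyloxy)buta-1,3-diene | COC(OC)=CC(=C)O[Si](C)(C)C
A5 | alternative 2 | bis[2-{2-[4-(benzyloxy)-3-methoxyphenyl]ethyl}-4-hydroxy-6-methoxyphenyl]methanone | O=C(c1c(CCc2ccc(OCc3ccccc3)c(OC)c2)cc(O)cc1OC)c1c(CCc2ccc(OCc3ccccc3)c(OC)c2)cc(O)cc1OC
A6 | alternative 3 | (3-fluoro-5-methoxyphenoxy)tri(propan-2-yl)silane | COc1cc(F)cc(O[Si](C(C)C)(C(C)C)C(C)C)c1
A7 | alternative 3 | 2-[4-(benzyloxy)-3-methoxyphenyl]ethylmagnesium bromide | COc1cc(CC[Mg]Br)ccc1OCc1ccccc1
A8 | alternative 3 | bis[2-{2-[4-(benzyloxy)-3-methoxyphenyl]ethyl}-6-methoxy-4-(triisopropylsilyloxy)phenyl]methanol | OC(c1c(CCc2ccc(OCc3ccccc3)c(OC)c2)cc(O[Si](C(C)C)(C(C)C)C(C)C)cc1OC)c1c(CCc2ccc(OCc3ccccc3)c(OC)c2)cc(O[Si](C(C)C)(C(C)C)C(C)C)cc1OC
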